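## Structural features

The target is a flavone: a benzo-fused 4-pyranone (rings A and C, sharing C4a–C8a) that carries ring B, a 2-hydroxy-6-methoxyphenyl group, on C2 through the C2–C1' bond. Ring A is fully substituted: methoxy groups on C5, C7 and C8, a free hydroxyl on C6, the ring oxygen O1 on C8a and the carbonyl carbon C4 on C4a, so that O1 and the 6-OH are para to each other as in a hydroquinone. There is no stereocenter; the only stereochemical element is the C2–C1' axis flanked by 2'-OH and 6'-OMe, which is not expected to be configurationally stable and needs no control. The fragile parts are the electron-rich ring A (oxidation towards a quinone once both para oxygens are unmasked), the 5-methoxy group peri to the carbonyl (cleaved by Lewis acids) and the pyranone ring (opened by hydroxide). The real difficulty is oxygen differentiation, not ring C: one free phenol among three methyl ethers on a hexasubstituted benzene, a second free phenol beside a methyl ether on ring B, and a C2–C1' bond crowded by two ortho substituents. The key step uses the fact that C8a, C8, C7 and C6 with their four oxygens are the four carbons of a squaric diester. The two carbonyl carbons become the hydroquinone carbons C8a and C6, the two methoxy-bearing carbons become C8 and C7. C5 and C4a come from a 1-methoxyalkenyl arm whose third carbon, an acetal, is C4.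

## Logic of the disconnections

19 from 18: the two O–Si bonds on O6 and O2' are cut last. Both phenols carry the same silyl group, so a single fluoride treatment frees them while the four methyl ethers stay. This keeps the oxidisable ring A masked to the end. The forward step must avoid Lewis acids because of the 5-methoxy group.

18 from 16 (through 17): the O1–C2 bond of ring C is cut. This reduces the heterocycle to an acyclic ynone with the C8a oxygen free and all carbons in place. The forward step must close the six-membered ring at C2 and not the five-membered ring at C3, so the closure is routed through the amine adduct 17, in which C2 is the only electrophilic carbon.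

16 from 15, and 15 from 9 and 12 (through 13 and 14): after adjusting C4 to the carbinol level, the C3–C4 bond is cut. This is the convergent step that joins ring A (9) to ring B with its two-carbon link (13, made in the flask from 12). The forward addition must tolerate the free phenol of 9, which is first turned into 14. The later oxidation must touch only the doubly activated carbinol.

12 from 11 and 11 from 10: the C3 carbon is removed as a one-carbon homologation of an aldehyde, and the O–Si bond of ring B is cut. 10 already has the 2'-oxygen free and the 6'-oxygen methylated, so ring B needs no differentiation step.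

9 from 8: the aldehyde at C4 is traced back to its dimethyl acetal, the form in which C4 passes through the ring-forming step.

8 from 5 (through 7 and 6): the C4a–C8a bond of ring A is cut in a retro-6π sense and the C8a–C6 bond is re-formed in a retro-4π sense. This replaces a hexasubstituted benzene by a four-membered ring that already holds four of the five ring A oxygens in the right order. The forward step must turn the silyloxy group outward on ring opening and must keep the ketene oxygen distinct from the silylated oxygen; both follow from the mechanism.

5 from 1 and 2 (through 3 and 4): the C5–C6 bond and the O–Si bond are cut. Both partners are simple commercial compounds. The forward step needs lithiation of 2 at C1 with retention of the alkene geometry, mono-addition to one carbonyl of 1, and silylation of the tertiary alkoxide 4 without ionising the acid-labile vinylogous acetal; the alkoxide is therefore trapped in the same flask with no amine base.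

## Other disconnections considered

Alternative 1: The cut is the C2–C1' bond, with a temporary ester between the 2'-oxygen and a carboxyl group on C3. In the forward step, zerovalent palladium (from Pd(OAc)2, tricyclohexylphosphine and potassium pivalate) inserts into the C–Br bond of the aryl ester A1. The arylpalladium species then metalates chromone C2–H and reductive elimination closes the six-membered lactone A2. Lactone opening and loss of the C3 carboxyl as carbon dioxide would give the benzyl ether A3, and hydrogenolysis the target.
- In favour: the doubly ortho-substituted C2–C1' bond is made intramolecularly, the 2'-oxygen is marked as the lactone oxygen, and the tether carbon leaves without trace.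
- Against: the plan does not address ring A. The ring A half of A1 needs a long sequence of classical aromatic substitution and ring closure before the key step. The C–Br bond lies between two oxygen substituents and should add slowly. The activated aryl ester and chromone C2 are exposed to pivalate and carbonate, and the hydroxide needed to open A2 can also open the pyranone.
- Comparison: on structure, this plan is better at the C2–C1' bond and has no flavone-versus-aurone question, because ring C exists before the coupling. The chosen plan is better at ring A, where the actual problem lies. On mechanism, a palladium-mediated C–H arylation with base stands against a reagent-free thermal pericyclic cascade; both are reasonable extensions of known chemistry. On step economy, the alternative is clearly longer once the synthesis of A1 is counted.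

Alternative 2: The cut is the C5–C6 bond of ring A, with rings C and B already in place. In the forward step, base forms the enolate of the pyranone keto ester A4 at the benzyloxy-bearing carbon. This attacks the ester carbonyl on C4a in a 6-exo-trig Claisen (Dieckmann-type) closure; loss of methanol and enolisation give the 5,7-diol A5. Double O-methylation to A6 and hydrogenolysis of both benzyl ethers would finish the synthesis.
- In favour: every ring A oxygen is placed by the chain, and the 6-oxygen arrives already distinguished as a benzyl ether. Both benzyl groups fall in one operation, which equals the single global deprotection of the chosen plan. Ring C and the C2–C1' bond are never at issue, which is better than the chosen plan on that point. The conditions are ionic and mild, with no ketene intermediate.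
- Against: A4 is a tetrasubstituted pyranone with an α-methoxy ketone side chain, and making it is longer than the whole chosen route. Its most acidic proton is on the methoxy-bearing carbon, so the productive enolate is the minor, equilibrating one. Alkoxide can open the pyranone, and the chelated 5-OH of A5 is methylated only under forcing conditions.
- Comparison: on structure, both plans fix the oxygen pattern unambiguously. On mechanism, the regiochemistry here rests on enolate equilibration, whereas in the chosen plan it is enforced by orbital symmetry and torquoselectivity. On step economy, the alternative is worse.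

Alternative 3: The cuts are C1'–C2' and C1'–C6', so that ring B is grown on the intact chromone. In the forward step, the lateral anion of the 2-methylchromone A7 is acylated by dimethyl glutarate A8. A second, intramolecular acylation of the resulting doubly stabilised carbanion closes ring B as the cyclohexane-1,3-dione A9. Mono-O-methylation of the symmetric dione and dehydrogenation would give A3, and hydrogenolysis the target.
- In favour: the crowded C2–C1' bond never has to be formed, which equals the chosen plan, where this bond also comes in ready-made. The symmetry of A9 makes the 2'-OH/6'-OMe distinction trivial, which is again equal, since the chosen plan buys this distinction in its ring B starting material.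
- Against: ring A is unsolved; A7 needs the same hexasubstituted aromatic precursor as alternative 1. The double acylation needs about three equivalents of strong amide base in the presence of a chromone open to attack at C2. The dehydrogenation must spare a benzyl ether and an electron-rich ring A.
- Comparison: on structure, the alternative handles ring B elegantly but leaves the harder ring A to classical chemistry. On mechanism, two carbanion acylations and an oxidation stand against one thermal rearrangement. On step economy, the alternative is longer.

Key step: step 2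

Remark: 2 is taken as the pure E isomer. In 3, 4 and 5 the descriptor stays E although the acetal carbon lies cis to the lithium or to the four-membered ring, because the methoxy group outranks both. 4, 5, 7 and 15 are racemic, with one enantiomer drawn where a centre is written.

Step 1
Reactants: 1 dimethyl squarate; 2 (E)-1,3,3-trimethoxypropene
Product: 5 (E)-4-(tert-butyldimethylsilyloxy)-2,3-dimethoxy-4-(1,3,3-trimethoxyprop-1-enyl)cyclobut-2-en-1-one (racemic), via vinyllithium 3 (not isolated), via lithium alkoxide 4 (not isolated)
Conditions: 2, t-BuLi, THF, −78 → −30 °C; then 1, THF, −78 °C; then TBSOTf, −78 → −30 °C; aq NaHCO3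
Reagents that add atoms: tert-butyldimethylsilyl trifluoromethanesulfonate, CC(C)(C)[Si](C)(C)OS(=O)(=O)C(F)(F)F
Why: Directed α-lithiation of the enol ether (the cis acetal oxygens chelate lithium, geometry retained) is followed by 1,2-addition of the vinyllithium to one carbonyl of the squarate and O-silylation of the lithium alkoxide in the same flask. Trapping the alkoxide directly, without an amine base, avoids the silyl triflate/amine conditions that open dimethyl acetals and avoids isolating the acid-sensitive tertiary alcohol. The quaternary carbon forms racemic and is flattened in step 2.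

Step 2
Reactants: 5 (E)-4-(tert-butyldimethylsilyloxy)-2,3-dimethoxy-4-(1,3,3-trimethoxyprop-1-enyl)cyclobut-2-en-1-one
Product: 8 4-(tert-butyldimethylsilyloxy)-2-(dimethoxymethyl)-3,5,6-trimethoxyphenol, via dienylketene 6 (not isolated), via cyclohexadienone 7 (not isolated)
Conditions: PhMe (degassed, 0.02 M), 110 °C
Reagents that add atoms: none
Why: Heating cleaves the C1–C4 bond of the cyclobutenone by conrotatory 4π electrocyclic ring opening; the closest known reaction type is the Moore rearrangement of 4-alkenyl-4-oxycyclobutenones made from squarates. The silyloxy donor on C4 turns outward (torquoselectivity), which puts the methoxyalkenyl arm cis to the ketene in 6. Ring A then closes by thermal disrotatory 6π electrocyclisation between the ketene carbon (C8a) and the alkene terminus (C4a) to give dienone 7, and enolisation of 7 aromatises the ring to 8. The acetal carbon lies on the inward side of the alkene terminus; this should be tolerated because the other terminus is an sp-hybridised ketene carbon with no inward substituent. No stereocenter survives: the quaternary carbon of 5 becomes sp2 and the sp3 carbon of 7 is lost on tautomerisation. The selectivity required is the distinction between the two hydroquinone oxygens, and the mechanism secures it: the ketene oxygen becomes the free phenol on C8a and the silyloxy carbon becomes C6. High dilution, degassing and base-washed glassware keep the ketene from bimolecular capture and the vinylogous acetal from ionising.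

Step 3
Reactants: 8 4-(tert-butyldimethylsilyloxy)-2-(dimethoxymethyl)-3,5,6-trimethoxyphenol
Product: 9 3-(tert-butyldimethylsilyloxy)-6-hydroxy-2,4,5-trimethoxybenzaldehyde
Conditions: PPTS (cat.), acetone–H2O, 23 °C
Reagents that add atoms: water, O
Why: Acid-catalysed acetal hydrolysis; an acetal ortho to a free phenol on an electron-rich ring ionises very easily, so a pyridinium salt suffices and the hindered aryl silyl ether is untouched.

Step 4
Reactants: 10 2-hydroxy-6-methoxybenzaldehyde
Product: 11 2-(tert-butyldimethylsilyloxy)-6-methoxybenzaldehyde
Conditions: TBSCl, imidazole, DMF, 23 °C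
Reagents that add atoms: tert-butyldimethylsilyl chloride, CC(C)(C)[Si](C)(C)Cl
Why: Standard imidazole-mediated O-silylation of a phenol; the same silyl group as on O6 is chosen so that both come off together at the end.

Step 5
Reactants: 11 2-(tert-butyldimethylsilyloxy)-6-methoxybenzaldehyde
Product: 12 tert-butyl[2-(2,2-dibromoethenyl)-3-methoxyphenoxy]dimethylsilane
Conditions: CBr4, PPh3, Et3N, CH2Cl2, 0 °C
Reagents that add atoms: carbon tetrabromide, BrC(Br)(Br)Br
Why: Ramirez dibromoolefination (first stage of the Corey–Fuchs sequence), a Wittig reaction of the ylide Ph3P=CBr2 with the aldehyde; triethylamine buffers traces of HBr so the aryl silyl ether persists.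

Step 6
Reactants: 12 tert-butyl[2-(2,2-dibromoethenyl)-3-methoxyphenoxy]dimethylsilane; 9 3-(tert-butyldimethylsilyloxy)-6-hydroxy-2,4,5-trimethoxybenzaldehyde
Product: 15 4-(tert-butyldimethylsilyloxy)-2-{3-[2-(tert-butyldimethylsilyloxy)-6-methoxyphenyl]-1-hydroxyprop-2-yn-1-yl}-3,5,6-trimethoxyphenol (racemic), via lithium acetylide 13 (not isolated), via lithium phenoxide 14 (not isolated)
Conditions: 12, n-BuLi (2 equiv), THF, −78 → 0 °C; 9, LiN(SiMe3)2, THF, −78 °C; combine, −78 → 0 °C; aq NH4Cl
Reagents that add atoms: none
Why: The second stage of the Corey–Fuchs alkyne synthesis (bromine–lithium exchange, Fritsch–Buttenberg–Wiechell rearrangement, deprotonation) gives acetylide 13 directly, and 13 adds 1,2 to the aldehyde. Converting the phenol into phenoxide 14 beforehand with a non-nucleophilic amide base saves an equivalent of 13. The carbinol centre forms without control (racemic) and is removed by the oxidation in step 7.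

Step 7
Reactants: 15 4-(tert-butyldimethylsilyloxy)-2-{3-[2-(tert-butyldimethylsilyloxy)-6-methoxyphenyl]-1-hydroxyprop-2-yn-1-yl}-3,5,6-trimethoxyphenol
Product: 16 1-[3-(tert-butyldimethylsilyloxy)-6-hydroxy-2,4,5-trimethoxyphenyl]-3-[2-(tert-butyldimethylsilyloxy)-6-methoxyphenyl]prop-2-yn-1-one
Conditions: MnO2 (activated, excess), CH2Cl2, 23 °C
Reagents that add atoms: none
Why: MnO2 oxidation selective for a benzylic and propargylic alcohol under neutral heterogeneous conditions; the phenol has no free ortho or para position for oxidative coupling and becomes hydrogen-bonded to the new carbonyl.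

Step 8
Reactants: 16 1-[3-(tert-butyldimethylsilyloxy)-6-hydroxy-2,4,5-trimethoxyphenyl]-3-[2-(tert-butyldimethylsilyloxy)-6-methoxyphenyl]prop-2-yn-1-one
Product: 19 6,2'-dihydroxy-5,7,8,6'-tetramethoxyflavone [6-hydroxy-2-(2-hydroxy-6-methoxyphenyl)-5,7,8-trimethoxy-4H-chromen-4-one], via enaminone 17 (not isolated), via bis-silyl flavone 18 (not isolated)
Conditions: Et2NH, EtOH, 50 °C; concentrate; then Bu4NF, AcOH, THF, 0 → 23 °C
Reagents that add atoms: none
Why: Conjugate addition of the secondary amine to the ynone gives β-enaminone 17, whose amine-bearing carbon (C2) is then attacked by the phenol with loss of diethylamine (6-endo-trig addition–elimination), so the five-membered aurone closure is excluded. Acetic-acid-buffered fluoride then cleaves both aryl silyl ethers in one operation without touching the methyl ethers; any silyl ether already lost in the amine stage converges on the same product.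

## Compound list

1 | dimethyl squarate (3,4-dimethoxycyclobut-3-ene-1,2-dione) | COC1=C(OC)C(=O)C1=O | starting material
2 | (E)-1,3,3-trimethoxypropene | CO/C=C/C(OC)OC | starting material
3 | (E)-(1,3,3-trimethoxyprop-1-en-1-yl)lithium (lithium cis to the acetal carbon) | [Li]/C(OC)=C\C(OC)OC | intermediate
4 | lithium 2,3-dimethoxy-4-oxo-1-[(E)-1,3,3-trimethoxyprop-1-enyl]cyclobut-2-en-1-olate (racemic) | COC1=C(OC)[C@](O[Li])(C1=O)/C(OC)=C\C(OC)OC | intermediate
5 | (E)-4-(tert-butyldimethylsilyloxy)-2,3-dimethoxy-4-(1,3,3-trimethoxyprop-1-enyl)cyclobut-2-en-1-one (racemic) | COC1=C(OC)[C@](O[Si](C)(C)C(C)(C)C)(C1=O)/C(OC)=C\C(OC)OC | intermediate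
6 | (3Z,5E)-4-(tert-butyldimethylsilyloxy)-2,3,5,7,7-pentamethoxyhepta-1,3,5-trien-1-one (dienylketene) | O=C=C(OC)/C(OC)=C(O[Si](C)(C)C(C)(C)C)\C(OC)=C/C(OC)OC | intermediate
7 | 4-(tert-butyldimethylsilyloxy)-6-(dimethoxymethyl)-2,3,5-trimethoxycyclohexa-2,4-dien-1-one (racemic) | COC1=C(OC)C(O[Si](C)(C)C(C)(C)C)=C(OC)[C@H](C(OC)OC)C1=O | intermediate
8 | 4-(tert-butyldimethylsilyloxy)-2-(dimethoxymethyl)-3,5,6-trimethoxyphenol | COC(OC)c1c(OC)c(O[Si](C)(C)C(C)(C)C)c(OC)c(OC)c1O | intermediate
9 | 3-(tert-butyldimethylsilyloxy)-6-hydroxy-2,4,5-trimethoxybenzaldehyde | O=Cc1c(OC)c(O[Si](C)(C)C(C)(C)C)c(OC)c(OC)c1O | intermediate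
10 | 2-hydroxy-6-methoxybenzaldehyde | COc1cccc(O)c1C=O | starting material
11 | 2-(tert-butyldimethylsilyloxy)-6-methoxybenzaldehyde | COc1cccc(O[Si](C)(C)C(C)(C)C)c1C=O | intermediate
12 | tert-butyl[2-(2,2-dibromoethenyl)-3-methoxyphenoxy]dimethylsilane | COc1cccc(O[Si](C)(C)C(C)(C)C)c1C=C(Br)Br | intermediate
13 | lithium [2-(tert-butyldimethylsilyloxy)-6-methoxyphenyl]acetylide | COc1cccc(O[Si](C)(C)C(C)(C)C)c1C#C[Li] | intermediate
14 | lithium 4-(tert-butyldimethylsilyloxy)-2-formyl-3,5,6-trimethoxyphenolate | [Li]Oc1c(OC)c(OC)c(O[Si](C)(C)C(C)(C)C)c(OC)c1C=O | intermediate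
15 | 4-(tert-butyldimethylsilyloxy)-2-{3-[2-(tert-butyldimethylsilyloxy)-6-methoxyphenyl]-1-hydroxyprop-2-yn-1-yl}-3,5,6-trimethoxyphenol (racemic) | COc1cccc(O[Si](C)(C)C(C)(C)C)c1C#CC(O)c1c(OC)c(O[Si](C)(C)C(C)(C)C)c(OC)c(OC)c1O | intermediate
16 | 1-[3-(tert-butyldimethylsilyloxy)-6-hydroxy-2,4,5-trimethoxyphenyl]-3-[2-(tert-butyldimethylsilyloxy)-6-methoxyphenyl]prop-2-yn-1-one | COc1cccc(O[Si](C)(C)C(C)(C)C)c1C#CC(=O)c1c(OC)c(O[Si](C)(C)C(C)(C)C)c(OC)c(OC)c1O | intermediate
17 | (E)-1-[3-(tert-butyldimethylsilyloxy)-6-hydroxy-2,4,5-trimethoxyphenyl]-3-[2-(tert-butyldimethylsilyloxy)-6-methoxyphenyl]-3-(diethylamino)prop-2-en-1-one | CCN(CC)/C(=C/C(=O)c1c(OC)c(O[Si](C)(C)C(C)(C)C)c(OC)c(OC)c1O)c1c(OC)cccc1O[Si](C)(C)C(C)(C)C | intermediate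
18 | 6-(tert-butyldimethylsilyloxy)-2-[2-(tert-butyldimethylsilyloxy)-6-methoxyphenyl]-5,7,8-trimethoxy-4H-chromen-4-one | COc1cccc(O[Si](C)(C)C(C)(C)C)c1-c1cc(=O)c2c(OC)c(O[Si](C)(C)C(C)(C)C)c(OC)c(OC)c2o1 | intermediate
19 | 6,2'-dihydroxy-5,7,8,6'-tetramethoxyflavone | COc1cccc(O)c1-c1cc(=O)c2c(OC)c(O)c(OC)c(OC)c2o1 | target

## Step count and least certain steps

Total: 8 steps. Longest linear sequence: 6 steps (steps 1, 2, 3, 6, 7, 8); ring B is prepared in steps 4 and 5 and joins at step 6.

Step 2 (key step).
- Risk: the acetal carbon must turn inward during the 6π closure. If this slows the closure, the ketene can be captured bimolecularly. In addition, at 110 °C methanol can be lost from the vinylogous acetal of 5 or from the o-hydroxybenzyl acetal of 8, leading to quinone-methide-type oligomerisation.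
- Fallback: introduce C4 after the aromatisation so that no acetal passes through the rearrangement. The fallback sets out from 1 and returns at 9. Methyl vinyl ether is lithiated with t-BuLi to 1-methoxyvinyllithium F1, which is added to 1 and silylated as in step 1 to give 4-(tert-butyldimethylsilyloxy)-2,3-dimethoxy-4-(1-methoxyethenyl)cyclobut-2-en-1-one F2. Its Moore rearrangement, with an unsubstituted alkene terminus, should give 4-(tert-butyldimethylsilyloxy)-2,3,5-trimethoxyphenol F3. Magnesium-mediated ortho-formylation (MgCl2, Et3N, paraformaldehyde) at the only free ring position then delivers 9.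

Step 1.
- Risk: the silyl triflate may ionise the vinylogous acetal in competition with silylation of the hindered alkoxide, or the silylation may be incomplete.
- Fallback: leave the oxygen free through the rearrangement and differentiate the hydroquinone afterwards. The fallback sets out from 4 and returns at 9. Quenching 4 with aqueous NH4Cl gives 4-hydroxy-2,3-dimethoxy-4-[(E)-1,3,3-trimethoxyprop-1-enyl]cyclobut-2-en-1-one F4, the classical Moore substrate. Thermolysis under argon gives 2-(dimethoxymethyl)-3,5,6-trimethoxybenzene-1,4-diol F5, and mild aqueous acid gives 3,6-dihydroxy-2,4,5-trimethoxybenzaldehyde F6. The hydroxyl that is not hydrogen-bonded to the aldehyde is then silylated selectively (TBSCl, imidazole) to give 9.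
- If the lithiation of 2 itself fails (attack at the acetal C–H or decomposition of 3), the fallback under step 2 applies.

Step 7.
- Risk: the free, very electron-rich phenol may be oxidised on the MnO2 surface towards a quinone with loss of the silyl group.
- Fallback: mask the phenol before the coupling. The fallback sets out from 9 and returns at 19. Silylation (TBSOTf, 2,6-lutidine) gives 3,6-bis(tert-butyldimethylsilyloxy)-2,4,5-trimethoxybenzaldehyde F7. Addition of 13 gives 1-[3,6-bis(tert-butyldimethylsilyloxy)-2,4,5-trimethoxyphenyl]-3-[2-(tert-butyldimethylsilyloxy)-6-methoxyphenyl]prop-2-yn-1-ol F8. Dess–Martin oxidation, now with no free phenol, gives the corresponding prop-2-yn-1-one F9. Diethylamine converts F9 into (E)-1-[3,6-bis(tert-butyldimethylsilyloxy)-2,4,5-trimethoxyphenyl]-3-[2-(tert-butyldimethylsilyloxy)-6-methoxyphenyl]-3-(diethylamino)prop-2-en-1-one F10. Buffered Bu4NF removes all three silyl groups, and the liberated C8a phenoxide displaces the amine to give 19.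

Step 8.
- Risk: the two ortho substituents of ring B hinder C2. The free phenoxide may then attack C3 in a 5-exo closure before the amine has added, or the sequence may stall at the enaminone.
- Fallback: pass through the 1,3-diketone, from which only the six-membered ring can form. The fallback sets out from 17 and returns at 18. Aqueous acidic hydrolysis of the vinylogous amide gives 1-[3-(tert-butyldimethylsilyloxy)-6-hydroxy-2,4,5-trimethoxyphenyl]-3-[2-(tert-butyldimethylsilyloxy)-6-methoxyphenyl]propane-1,3-dione F11, the intermediate of a Baker–Venkataraman flavone synthesis. Mild acid-catalysed cyclodehydration (p-TsOH, PhMe, 80 °C), chosen to keep the ring B silyl ether in place, gives 18, which is desilylated as in the second stage of step 8.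

## Further compounds

F1 | step 2 | 1-methoxyvinyllithium | [Li]C(=C)OC
F2 | step 2 | 4-(tert-butyldimethylsilyloxy)-2,3-dimethoxy-4-(1-methoxyethenyl)cyclobut-2-en-1-one (racemic) | COC1=C(OC)[C@](O[Si](C)(C)C(C)(C)C)(C1=O)C(=C)OC
F3 | step 2 | 4-(tert-butyldimethylsilyloxy)-2,3,5-trimethoxyphenol | COc1cc(O)c(OC)c(OC)c1O[Si](C)(C)C(C)(C)C
F4 | step 1 | 4-hydroxy-2,3-dimethoxy-4-[(E)-1,3,3-trimethoxyprop-1-enyl]cyclobut-2-en-1-one (racemic) | COC1=C(OC)[C@](O)(C1=O)/C(OC)=C\C(OC)OC
F5 | step 1 | 2-(dimethoxymethyl)-3,5,6-trimethoxybenzene-1,4-diol | COC(OC)c1c(OC)c(O)c(OC)c(OC)c1O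
F6 | step 1 | 3,6-dihydroxy-2,4,5-trimethoxybenzaldehyde | O=Cc1c(OC)c(O)c(OC)c(OC)c1O
F7 | step 7 | 3,6-bis(tert-butyldimethylsilyloxy)-2,4,5-trimethoxybenzaldehyde | O=Cc1c(OC)c(O[Si](C)(C)C(C)(C)C)c(OC)c(OC)c1O[Si](C)(C)C(C)(C)C
F8 | step 7 | 1-[3,6-bis(tert-butyldimethylsilyloxy)-2,4,5-trimethoxyphenyl]-3-[2-(tert-butyldimethylsilyloxy)-6-methoxyphenyl]prop-2-yn-1-ol (racemic) | COc1cccc(O[Si](C)(C)C(C)(C)C)c1C#CC(O)c1c(OC)c(O[Si](C)(C)C(C)(C)C)c(OC)c(OC)c1O[Si](C)(C)C(C)(C)C
F9 | step 7 | 1-[3,6-bis(tert-butyldimethylsilyloxy)-2,4,5-trimethoxyphenyl]-3-[2-(tert-butyldimethylsilyloxy)-6-methoxyphenyl]prop-2-yn-1-one | COc1cccc(O[Si](C)(C)C(C)(C)C)c1C#CC(=O)c1c(OC)c(O[Si](C)(C)C(C)(C)C)c(OC)c(OC)c1O[Si](C)(C)C(C)(C)C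
F10 | step 7 | (E)-1-[3,6-bis(tert-butyldimethylsilyloxy)-2,4,5-trimethoxyphenyl]-3-[2-(tert-butyldimethylsilyloxy)-6-methoxyphenyl]-3-(diethylamino)prop-2-en-1-one | CCN(CC)/C(=C/C(=O)c1c(OC)c(O[Si](C)(C)C(C)(C)C)c(OC)c(OC)c1O[Si](C)(C)C(C)(C)C)c1c(OC)cccc1O[Si](C)(C)C(C)(C)C
F11 | step 8 | 1-[3-(tert-butyldimethylsilyloxy)-6-hydroxy-2,4,5-trimethoxyphenyl]-3-[2-(tert-butyldimethylsilyloxy)-6-methoxyphenyl]propane-1,3-dione | COc1cccc(O[Si](C)(C)C(C)(C)C)c1C(=O)CC(=O)c1c(OC)c(O[Si](C)(C)C(C)(C)C)c(OC)c(OC)c1O
A1 | alternative 1 | 2-bromo-3-methoxyphenyl 6-(benzyloxy)-5,7,8-trimethoxy-4-oxo-4H-chromene-3-carboxylate | COc1cccc(OC(=O)c2coc3c(OC)c(OC)c(OCc4ccccc4)c(OC)c3c2=O)c1Br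
A2 | alternative 1 | 9-(benzyloxy)-1,8,10,11-tetramethoxy-6H,7H-chromeno[4,3-b]chromene-6,7-dione | COc1cccc2oc(=O)c3c(=O)c4c(OC)c(OCc5ccccc5)c(OC)c(OC)c4oc3c12
A3 | alternative 1 | 6-(benzyloxy)-2-(2-hydroxy-6-methoxyphenyl)-5,7,8-trimethoxy-4H-chromen-4-one | COc1cccc(O)c1-c1cc(=O)c2c(OC)c(OCc3ccccc3)c(OC)c(OC)c2o1
A4 | alternative 2 | methyl 2-[3-(benzyloxy)-1-methoxy-2-oxopropyl]-6-[2-(benzyloxy)-6-methoxyphenyl]-4-oxo-4H-pyran-3-carboxylate (racemic) | COC(=O)c1c(C(OC)C(=O)COCc2ccccc2)oc(-c2c(OC)cccc2OCc2ccccc2)cc1=O
A5 | alternative 2 | 6-(benzyloxy)-2-[2-(benzyloxy)-6-methoxyphenyl]-5,7-dihydroxy-8-methoxy-4H-chromen-4-one | COc1cccc(OCc2ccccc2)c1-c1cc(=O)c2c(O)c(OCc3ccccc3)c(O)c(OC)c2o1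
A6 | alternative 2 | 6-(benzyloxy)-2-[2-(benzyloxy)-6-methoxyphenyl]-5,7,8-trimethoxy-4H-chromen-4-one | COc1cccc(OCc2ccccc2)c1-c1cc(=O)c2c(OC)c(OCc3ccccc3)c(OC)c(OC)c2o1
A7 | alternative 3 | 6-(benzyloxy)-5,7,8-trimethoxy-2-methyl-4H-chromen-4-one | Cc1cc(=O)c2c(OC)c(OCc3ccccc3)c(OC)c(OC)c2o1
A8 | alternative 3 | dimethyl glutarate | COC(=O)CCCC(=O)OC
A9 | alternative 3 | 6-(benzyloxy)-2-(2-hydroxy-6-oxocyclohex-1-en-1-yl)-5,7,8-trimethoxy-4H-chromen-4-one | O=C1CCCC(O)=C1c1cc(=O)c2c(OC)c(OCc3ccccc3)c(OC)c(OC)c2o1
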